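**Plan**

Ring A is the salicyloyl ring, numbered from the carbon that bears the depside carbonyl (hydroxyl at position 2, methoxy at position 4, 2-oxoheptyl chain at position 6); ring B is the benzoic acid ring, numbered from the carboxyl-bearing carbon (methoxy at position 2, depside oxygen at position 4, 2-oxoheptyl chain at position 6).
The retrosynthesis first cuts the depside on both sides of its carbonyl: this single carbon lies between position 1 of ring A and the oxygen on position 4 of ring B, so it can enter as carbon monoxide between a ring A aryl iodide and a ring B phenol.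
Next the aryl–carboxyl bond of ring B is cut back to the same aryl iodide (magnesium exchange, Boc2O), and in both rings the CH2C(=O)–pentyl bond is cut to an arylacetate and pentylmagnesium bromide.
Forward: methyl 3,5-dihydroxyphenylacetate gives in four steps one symmetric dibenzyloxy aryl iodide with the ketone masked as a dioxolane; part of it becomes the ring B tert-butyl ester diol, and iodide, CO and the unchelated para hydroxyl of ring B are then joined. No ring is formed anywhere; both benzene rings come from the starting material.
Hydrogen bonding to the two ester carbonyls then directs the two O-methylations (position 2 of ring B before, position 4 of ring A after debenzylation), and aqueous acid frees the acid and both ketones.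
The target has no stereocentre, so no stereochemistry has to be set.

Key step: step 7

Remark: a hydroxyl hydrogen-bonded to an ortho ester carbonyl is assumed to be clearly less acidic and less nucleophilic than the free para hydroxyl, as is usual for 2,4-dihydroxybenzoates; N,O-dimethylhydroxylamine hydrochloride, pentylmagnesium bromide and carbon monoxide are taken as purchased.

**Route**

Step 1
Reactants: 1 methyl 3,5-dihydroxyphenylacetate
Product: 2 methyl 3,5-bis(benzyloxy)phenylacetate
Conditions: BnBr (2.4 equiv), K2CO3 (3 equiv), acetone, reflux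
Reagents that add atoms: benzyl bromide, BrCc1ccccc1
Why: Williamson ether synthesis: K2CO3 deprotonates only the two phenols (the arylacetate CH2 is far less acidic), so both hydroxyls should be benzylated without C-alkylation.

Step 2
Reactants: 2 methyl 3,5-bis(benzyloxy)phenylacetate; 3 N,O-dimethylhydroxylamine hydrochloride; 4 pentylmagnesium bromide
Product: 6 1-[3,5-bis(benzyloxy)phenyl]heptan-2-one, via Weinreb amide 5 (not isolated)
Conditions: 3 (1.5 equiv), iPrMgCl (3.0 equiv), THF, −20 °C; then 4 (3 equiv), −20 → 0 °C; aq. NH4Cl
Reagents that add atoms: none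
Why: Weinreb ketone synthesis run in one flask: the chloromagnesium amide from 3 and iPrMgCl converts the methyl ester into amide 5, and the five-membered magnesium chelate formed when 4 adds to 5 should persist until the quench, so the ketone appears only on work-up and is not attacked a second time.

Step 3
Reactants: 6 1-[3,5-bis(benzyloxy)phenyl]heptan-2-one
Product: 7 2-{[3,5-bis(benzyloxy)phenyl]methyl}-2-pentyl-1,3-dioxolane
Conditions: ethylene glycol (5 equiv), TsOH·H2O (5 mol %), toluene, reflux (Dean–Stark)
Reagents that add atoms: ethylene glycol, OCCO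
Why: Acid-catalysed ketalisation with azeotropic removal of water should convert the unhindered, non-conjugated ketone fully into the 1,3-dioxolane, while the benzyl ethers are inert to catalytic TsOH.

Step 4
Reactants: 7 2-{[3,5-bis(benzyloxy)phenyl]methyl}-2-pentyl-1,3-dioxolane
Product: 8 2-{[3,5-bis(benzyloxy)-2-iodophenyl]methyl}-2-pentyl-1,3-dioxolane (ring A aryl iodide)
Conditions: NIS (1.05 equiv), MeCN, 0 °C → rt, dark
Reagents that add atoms: N-iodosuccinimide, O=C1CCC(=O)N1I
Why: Electrophilic aromatic iodination of a resorcinol diether: the two positions next to the side chain are equivalent by symmetry and each is para to one benzyloxy group and ortho to the other, whereas the position between the two benzyloxy groups has no para donor and is flanked on both sides, so one equivalent of NIS under neutral conditions (which spare the ketal) should give a single mono-iodide.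

Step 5
Reactants: 8 2-{[3,5-bis(benzyloxy)-2-iodophenyl]methyl}-2-pentyl-1,3-dioxolane
Product: 10 tert-butyl 2,4-bis(benzyloxy)-6-[(2-pentyl-1,3-dioxolan-2-yl)methyl]benzoate, via arylmagnesium chloride 9 (not isolated)
Conditions: iPrMgCl·LiCl (1.2 equiv), THF, 0 °C → rt; then Boc2O (1.5 equiv), 0 °C → rt; aq. NH4Cl
Reagents that add atoms: di-tert-butyl dicarbonate, CC(C)(C)OC(=O)OC(=O)OC(C)(C)C
Why: Iodine–magnesium exchange, assisted by the ortho benzyloxy oxygen, should give arylmagnesium chloride 9, which is acylated by Boc2O with loss of tert-butyl carbonate (tert-butoxycarbonylation of a Grignard reagent), while the ethers and the ketal do not react with organomagnesium reagents.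

Step 6
Reactants: 10 tert-butyl 2,4-bis(benzyloxy)-6-[(2-pentyl-1,3-dioxolan-2-yl)methyl]benzoate
Product: 11 tert-butyl 2,4-dihydroxy-6-[(2-pentyl-1,3-dioxolan-2-yl)methyl]benzoate (ring B phenol)
Conditions: H2 (1 atm), 10% Pd/C, EtOAc, rt
Reagents that add atoms: none
Why: Catalytic hydrogenolysis of the two O-benzyl groups over Pd/C in a neutral solvent should leave the tert-butyl ester and the dioxolane untouched.

Step 7
Reactants: 8 2-{[3,5-bis(benzyloxy)-2-iodophenyl]methyl}-2-pentyl-1,3-dioxolane; 12 carbon monoxide; 11 tert-butyl 2,4-dihydroxy-6-[(2-pentyl-1,3-dioxolan-2-yl)methyl]benzoate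
Product: 13 tert-butyl 4-({2,4-bis(benzyloxy)-6-[(2-pentyl-1,3-dioxolan-2-yl)methyl]benzoyl}oxy)-2-hydroxy-6-[(2-pentyl-1,3-dioxolan-2-yl)methyl]benzoate
Conditions: 11 (1.2 equiv), Pd(OAc)2 (5 mol %), Xantphos (6 mol %), Et3N (3 equiv), CO (2 bar), toluene, 90 °C
Reagents that add atoms: none
Why: Pd(OAc)2 is reduced in the flask to zerovalent palladium carrying Xantphos, which inserts into the C–I bond of 8; carbon monoxide then inserts into the crowded aryl–palladium bond to give a divalent aroylpalladium iodide, and the triethylammonium phenoxide of 11 replaces iodide and leaves with the acyl group by C–O reductive elimination, forming the bond from position 1 of ring A to the carbonyl carbon and the bond from that carbon to the oxygen on position 4 of ring B, and returning zerovalent palladium. The closest known reaction type is the palladium-catalysed aryloxycarbonylation (carbonylative esterification) of aryl iodides with phenols under Pd(OAc)2/Xantphos and an amine base. No ring is closed and no stereocentre is created. Two selectivities are needed: carbon monoxide insertion must outrun direct aryl ether formation, which should be secured by the carbon monoxide pressure, the wide-bite-angle ligand and the relief of strain when the doubly ortho-flanked aryl group migrates to CO; and acylation must go only to the hydroxyl at position 4 of ring B, which should follow because the hydroxyl at position 2 is held in a six-membered hydrogen bond to the tert-butyl ester carbonyl, is markedly less acidic and is not deprotonated by Et3N. The dioxolanes keep both benzylic ketones from enolising, so no enolate can capture the aroylpalladium to close an isocoumarin. Because the acyl group is assembled on palladium, no 2,6-disubstituted benzoic acid has to be activated.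

Step 8
Reactants: 13 tert-butyl 4-({2,4-bis(benzyloxy)-6-[(2-pentyl-1,3-dioxolan-2-yl)methyl]benzoyl}oxy)-2-hydroxy-6-[(2-pentyl-1,3-dioxolan-2-yl)methyl]benzoate
Product: 14 tert-butyl 4-({2,4-bis(benzyloxy)-6-[(2-pentyl-1,3-dioxolan-2-yl)methyl]benzoyl}oxy)-2-methoxy-6-[(2-pentyl-1,3-dioxolan-2-yl)methyl]benzoate
Conditions: MeI (3 equiv), K2CO3 (3 equiv), acetone, reflux
Reagents that add atoms: iodomethane, CI
Why: Williamson O-methylation: the only free hydroxyl is the hydrogen-bonded one next to the tert-butyl ester, which needs excess MeI and reflux, and the depside carbonyl is shielded by its two ortho substituents on ring A, so attack of the phenoxide on it should remain slow.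

Step 9
Reactants: 14 tert-butyl 4-({2,4-bis(benzyloxy)-6-[(2-pentyl-1,3-dioxolan-2-yl)methyl]benzoyl}oxy)-2-methoxy-6-[(2-pentyl-1,3-dioxolan-2-yl)methyl]benzoate
Product: 15 tert-butyl 4-({2,4-dihydroxy-6-[(2-pentyl-1,3-dioxolan-2-yl)methyl]benzoyl}oxy)-2-methoxy-6-[(2-pentyl-1,3-dioxolan-2-yl)methyl]benzoate
Conditions: H2 (1 atm), 10% Pd/C, EtOAc, rt
Reagents that add atoms: none
Why: Hydrogenolysis of the two benzyl ethers of ring A over Pd/C should proceed cleanly because the aryl ester, the tert-butyl ester and the dioxolanes are stable to these conditions.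

Step 10
Reactants: 15 tert-butyl 4-({2,4-dihydroxy-6-[(2-pentyl-1,3-dioxolan-2-yl)methyl]benzoyl}oxy)-2-methoxy-6-[(2-pentyl-1,3-dioxolan-2-yl)methyl]benzoate
Product: 16 tert-butyl 4-({2-hydroxy-4-methoxy-6-[(2-pentyl-1,3-dioxolan-2-yl)methyl]benzoyl}oxy)-2-methoxy-6-[(2-pentyl-1,3-dioxolan-2-yl)methyl]benzoate
Conditions: MeI (1.1 equiv), K2CO3 (1.1 equiv), acetone, rt
Reagents that add atoms: iodomethane, CI
Why: Site-selective Williamson methylation as known for 2,4-dihydroxybenzoates: the ring A hydroxyl para to the ester carbonyl is the more acidic and is free, while the ortho hydroxyl is tied up in a hydrogen bond to the depside carbonyl, so one equivalent of MeI with K2CO3 at room temperature should stop at the para methyl ether.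

Step 11
Reactants: 16 tert-butyl 4-({2-hydroxy-4-methoxy-6-[(2-pentyl-1,3-dioxolan-2-yl)methyl]benzoyl}oxy)-2-methoxy-6-[(2-pentyl-1,3-dioxolan-2-yl)methyl]benzoate
Product: 17 4-{[2-hydroxy-4-methoxy-6-(2-oxoheptyl)benzoyl]oxy}-2-methoxy-6-(2-oxoheptyl)benzoic acid (target)
Conditions: TFA/H2O/CH2Cl2 (9:1:10), 0 °C → rt
Reagents that add atoms: water, O
Why: Acid-catalysed hydrolysis of both dioxolanes and acidolysis of the tert-butyl ester through the tert-butyl cation should occur together in aqueous TFA, to which the aryl ester, the methyl ethers and the phenol are inert, and the water present both traps the cation and disfavours dehydrative enol lactonisation.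

**Compound list**

1 | methyl 3,5-dihydroxyphenylacetate | COC(=O)Cc1cc(O)cc(O)c1 | starting material
2 | methyl 3,5-bis(benzyloxy)phenylacetate | COC(=O)Cc1cc(OCc2ccccc2)cc(OCc2ccccc2)c1 | intermediate
3 | N,O-dimethylhydroxylamine hydrochloride | CNOC.Cl | starting material
4 | pentylmagnesium bromide | CCCCC[Mg]Br | starting material
5 | 2-[3,5-bis(benzyloxy)phenyl]-N-methoxy-N-methylacetamide (Weinreb amide, not isolated) | CON(C)C(=O)Cc1cc(OCc2ccccc2)cc(OCc2ccccc2)c1 | intermediate
6 | 1-[3,5-bis(benzyloxy)phenyl]heptan-2-one | CCCCCC(=O)Cc1cc(OCc2ccccc2)cc(OCc2ccccc2)c1 | intermediate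
7 | 2-{[3,5-bis(benzyloxy)phenyl]methyl}-2-pentyl-1,3-dioxolane | CCCCCC1(Cc2cc(OCc3ccccc3)cc(OCc3ccccc3)c2)OCCO1 | intermediate
8 | 2-{[3,5-bis(benzyloxy)-2-iodophenyl]methyl}-2-pentyl-1,3-dioxolane (ring A aryl iodide) | CCCCCC1(Cc2cc(OCc3ccccc3)cc(OCc3ccccc3)c2I)OCCO1 | intermediate
9 | {2,4-bis(benzyloxy)-6-[(2-pentyl-1,3-dioxolan-2-yl)methyl]phenyl}magnesium chloride (not isolated) | CCCCCC1(Cc2cc(OCc3ccccc3)cc(OCc3ccccc3)c2[Mg]Cl)OCCO1 | intermediate
10 | tert-butyl 2,4-bis(benzyloxy)-6-[(2-pentyl-1,3-dioxolan-2-yl)methyl]benzoate | CCCCCC1(Cc2cc(OCc3ccccc3)cc(OCc3ccccc3)c2C(=O)OC(C)(C)C)OCCO1 | intermediate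
11 | tert-butyl 2,4-dihydroxy-6-[(2-pentyl-1,3-dioxolan-2-yl)methyl]benzoate (ring B phenol) | CCCCCC1(Cc2cc(O)cc(O)c2C(=O)OC(C)(C)C)OCCO1 | intermediate
12 | carbon monoxide | [C-]#[O+] | starting material
13 | tert-butyl 4-({2,4-bis(benzyloxy)-6-[(2-pentyl-1,3-dioxolan-2-yl)methyl]benzoyl}oxy)-2-hydroxy-6-[(2-pentyl-1,3-dioxolan-2-yl)methyl]benzoate | CCCCCC1(Cc2cc(OCc3ccccc3)cc(OCc3ccccc3)c2C(=O)Oc2cc(O)c(C(=O)OC(C)(C)C)c(CC3(CCCCC)OCCO3)c2)OCCO1 | intermediate
14 | tert-butyl 4-({2,4-bis(benzyloxy)-6-[(2-pentyl-1,3-dioxolan-2-yl)methyl]benzoyl}oxy)-2-methoxy-6-[(2-pentyl-1,3-dioxolan-2-yl)methyl]benzoate | CCCCCC1(Cc2cc(OCc3ccccc3)cc(OCc3ccccc3)c2C(=O)Oc2cc(OC)c(C(=O)OC(C)(C)C)c(CC3(CCCCC)OCCO3)c2)OCCO1 | intermediate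
15 | tert-butyl 4-({2,4-dihydroxy-6-[(2-pentyl-1,3-dioxolan-2-yl)methyl]benzoyl}oxy)-2-methoxy-6-[(2-pentyl-1,3-dioxolan-2-yl)methyl]benzoate | CCCCCC1(Cc2cc(O)cc(O)c2C(=O)Oc2cc(OC)c(C(=O)OC(C)(C)C)c(CC3(CCCCC)OCCO3)c2)OCCO1 | intermediate
16 | tert-butyl 4-({2-hydroxy-4-methoxy-6-[(2-pentyl-1,3-dioxolan-2-yl)methyl]benzoyl}oxy)-2-methoxy-6-[(2-pentyl-1,3-dioxolan-2-yl)methyl]benzoate | CCCCCC1(Cc2cc(OC)cc(O)c2C(=O)Oc2cc(OC)c(C(=O)OC(C)(C)C)c(CC3(CCCCC)OCCO3)c2)OCCO1 | intermediate
17 | 4-{[2-hydroxy-4-methoxy-6-(2-oxoheptyl)benzoyl]oxy}-2-methoxy-6-(2-oxoheptyl)benzoic acid | CCCCCC(=O)Cc1cc(OC)cc(O)c1C(=O)Oc1cc(CC(=O)CCCCC)c(C(=O)O)c(OC)c1 | target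

**Step count**

Total steps: 11. Longest linear sequence: 11 steps (1 to 17 through 8, 10, 11 and 13). The iodide 8 is used twice, once in step 5 as the source of ring B and once in step 7 as ring A.

**Steps most likely to fail, with fallbacks**

Step 7 is the first concern. Oxidative addition and carbonylation at the doubly ortho-flanked iodide may be slow enough for reductive deiodination to compete, or acylation may spill over to the hydrogen-bonded hydroxyl at position 2 of ring B. The fallback leaves carbonylation aside and sets out from 8. Iodine–magnesium exchange with iPrMgCl·LiCl in THF gives the arylmagnesium chloride 9, which is quenched with CO2 and worked up at about pH 4 to give 2,4-bis(benzyloxy)-6-[(2-pentyl-1,3-dioxolan-2-yl)methyl]benzoic acid F1. The neutral chlorinating agent 1-chloro-N,N,2-trimethylprop-1-en-1-amine in CH2Cl2 (no HCl is released, so the ketal is safe) converts it into 2,4-bis(benzyloxy)-6-[(2-pentyl-1,3-dioxolan-2-yl)methyl]benzoyl chloride F2. Acylation of phenol 11 with this acid chloride (Et3N, catalytic DMAP, CH2Cl2) should again take place at the free hydroxyl at position 4 of ring B, and the route is rejoined at 13.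

Step 10 is the second concern. Methylation may run on to the hydrogen-bonded hydroxyl at position 2 of ring A, or the phenoxides formed under carbonate may attack the now less shielded depside carbonyl and cause acyl transfer between molecules. The fallback sets out from 15 and uses a Mitsunobu etherification with methanol (PPh3, DIAD, THF, 0 °C → rt). It needs no phenoxide base and engages only the more acidic, non-hydrogen-bonded hydroxyl at position 4 of ring A. It comes back to the route at 16 and makes no new compound (F0).

Step 11 is the third concern. Once the ketones are free in strong acid, their enols may lactonise onto the neighbouring carboxyl or onto the depside carbonyl (isocoumarin formation, in the second case with loss of ring B), and the tert-butyl cation may alkylate the activated ring A. The fallback separates the two deprotections and sets out from 16. Pyridinium p-toluenesulfonate in acetone/H2O (10:1) at 50 °C removes both dioxolanes under weakly acidic conditions and gives tert-butyl 4-{[2-hydroxy-4-methoxy-6-(2-oxoheptyl)benzoyl]oxy}-2-methoxy-6-(2-oxoheptyl)benzoate F3. The tert-butyl ester is then cleaved with the Lewis acid ZnBr2 in CH2Cl2 at rt, followed by aqueous work-up, which arrives at 17 without exposure to a strong protic acid.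

**Further compounds**

F1 | step 7 | 2,4-bis(benzyloxy)-6-[(2-pentyl-1,3-dioxolan-2-yl)methyl]benzoic acid | CCCCCC1(Cc2cc(OCc3ccccc3)cc(OCc3ccccc3)c2C(=O)O)OCCO1
F2 | step 7 | 2,4-bis(benzyloxy)-6-[(2-pentyl-1,3-dioxolan-2-yl)methyl]benzoyl chloride | CCCCCC1(Cc2cc(OCc3ccccc3)cc(OCc3ccccc3)c2C(=O)Cl)OCCO1
F0 | step 10 | none | none
F3 | step 11 | tert-butyl 4-{[2-hydroxy-4-methoxy-6-(2-oxoheptyl)benzoyl]oxy}-2-methoxy-6-(2-oxoheptyl)benzoate | CCCCCC(=O)Cc1cc(OC)cc(O)c1C(=O)Oc1cc(OC)c(C(=O)OC(C)(C)C)c(CC(=O)CCCCC)c1
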